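**Retrosynthetic overview**
1. Target 21 comes from 20 by one acidolysis (tert-butyl ester, silyl ether, 6,15-acetal). The side-chain ester comes from acryloylation and a Morita–Baylis–Hillman reaction at 8-OH, and C11=C13 from a Wittig reaction on an α-keto ester.
2. Ring B is formed last: C6–C7 and C7–C8 by a new [5+1] double aldol of tert-butyl pyruvate (13) with 1,5-dialdehyde 12, which sets C5–C8.
3. Dialdehyde 12 comes from ozonolysis of the vinyl and allyl groups of 11; C15 comes from Wittig homologation of the C4 ketone of 9.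
4. Ring A is formed first as a six-membered ring: semipinacol ring expansion of spiro vinyl-oxirane 8 (1,2-shift of C10), made from cyclopentanone 7.
5. Ketone 7 comes from 2-methylcyclopentane-1,3-dione (1) and allyl bromide (2) by allylation, CBS desymmetrisation and Mitsunobu inversion at the future C1.

Assumption: the target is taken as the open 6-hydroxy-15-aldehyde as drawn (a 6,15-lactol tautomer may coexist); decalins are named with eudesmane numbering (C14 = CH3 on C10, C15 on C4, C11–C13 on C7; α = lower face, β = upper face).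

**Route**

Step 1
Reactants: 1 2-methylcyclopentane-1,3-dione; 2 allyl bromide
Product: 3 2-methyl-2-(prop-2-en-1-yl)cyclopentane-1,3-dione
Conditions: 1 M aq. NaOH, rt
Reagents that add atoms: none
Why: C-alkylation (SN2) of the sodium enolate of the cyclic 1,3-dione gives the 2,2-disubstituted dione; no stereocentre is formed (C2 is prochiral).

Step 2
Reactants: 3 2-methyl-2-(prop-2-en-1-yl)cyclopentane-1,3-dione
Product: 4 (2S,3S)-3-hydroxy-2-methyl-2-(prop-2-en-1-yl)cyclopentan-1-one
Conditions: (R)-Me-CBS (0.2 equiv), catecholborane, toluene, −78 °C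
Reagents that add atoms: none
Why: Corey–Bakshi–Shibata reduction: the oxazaborolidine delivers hydride to one enantiotopic carbonyl from the face cis to the methyl group, which fixes the quaternary carbon (future C10) as S and gives the 3S carbinol (OH cis to allyl), the usual outcome for 2-alkyl-2-methylcyclopentane-1,3-diones.

Step 3
Reactants: 4 (2S,3S)-3-hydroxy-2-methyl-2-(prop-2-en-1-yl)cyclopentan-1-one
Product: 6 (2S,3R)-3-hydroxy-2-methyl-2-(prop-2-en-1-yl)cyclopentan-1-one, via formate ester 5 (not isolated)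
Conditions: PPh3, DIAD, HCO2H, THF, 0 °C → rt; then NaHCO3, MeOH, rt
Reagents that add atoms: formic acid, OC=O
Why: Mitsunobu reaction: SN2 displacement of the activated alcohol by formate inverts C3 (as in inversions of 17-hydroxy steroids), so the oxygen is now cis to the methyl group (future 1β-OH); the labile formate is removed by mild methanolysis to avoid retro-aldol of the β-hydroxy ketone.

Step 4
Reactants: 6 (2S,3R)-3-hydroxy-2-methyl-2-(prop-2-en-1-yl)cyclopentan-1-one
Product: 7 (2S,3R)-3-[(tert-butyldimethylsilyl)oxy]-2-methyl-2-(prop-2-en-1-yl)cyclopentan-1-one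
Conditions: TBSOTf, 2,6-lutidine, CH2Cl2, −78 °C
Reagents that add atoms: tert-butyldimethylsilyl triflate, CC(C)(C)[Si](C)(C)OS(=O)(=O)C(F)(F)F
Why: Silyl ether formation with a silyl triflate and a hindered base protects the neopentyl-type alcohol; no stereocentre is touched.

Step 5
Reactants: 7 (2S,3R)-3-[(tert-butyldimethylsilyl)oxy]-2-methyl-2-(prop-2-en-1-yl)cyclopentan-1-one; 2 allyl bromide
Product: 8 tert-butyl{[(4S,5R)-2-ethenyl-4-methyl-4-(prop-2-en-1-yl)-1-oxaspiro[2.4]heptan-5-yl]oxy}dimethylsilane (both configurations at C2 and C3)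
Conditions: tetrahydrothiophene, THF, rt (with 2); KHMDS, −78 °C; then 7, −78 → 0 °C
Reagents that add atoms: none
Why: Corey–Chaykovsky-type epoxidation with a semi-stabilised allylsulfonium ylide (made in the flask from 2 and tetrahydrothiophene) converts the ketone into the spiro vinyl-oxirane; both oxirane centres are lost or become epimerisable in step 6, so their configuration does not matter.

Step 6
Reactants: 8 spiro vinyl-oxirane
Product: 9 (2R,3R,4R)-4-[(tert-butyldimethylsilyl)oxy]-2-ethenyl-3-methyl-3-(prop-2-en-1-yl)cyclohexan-1-one (vinyl trans to allyl as major C2 epimer)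
Conditions: BF3·OEt2 (0.2 equiv), CH2Cl2, −78 °C
Reagents that add atoms: none
Why: Semipinacol (Meinwald-type) ring expansion: BF3 opens the oxirane at the allylic carbon and the more substituted ring carbon (C10) undergoes a 1,2-shift with retention, inserting C5 between C10 and the new C4 ketone; C5 is α to the ketone, hence epimerisable, and is fixed in step 9.

Step 7
Reactants: 9 (2R,3R,4R)-4-[(tert-butyldimethylsilyl)oxy]-2-ethenyl-3-methyl-3-(prop-2-en-1-yl)cyclohexan-1-one
Product: 11 tert-butyl{[(1R,2R,3S,4R)-4-(dimethoxymethyl)-3-ethenyl-2-methyl-2-(prop-2-en-1-yl)cyclohexyl]oxy}dimethylsilane, via enol ether 10 (not isolated)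
Conditions: Ph3P(Cl)CH2OMe, KHMDS, THF, 0 °C → rt; then MeOH, PPTS (cat.), rt
Reagents that add atoms: (methoxymethyl)triphenylphosphonium chloride, COC[P+](c1ccccc1)(c1ccccc1)c1ccccc1.[Cl-]; methanol, CO
Why: Wittig methoxymethylenation of the C4 ketone followed by acid-catalysed addition of methanol to the enol ether gives the dimethyl acetal; axial protonation and acid equilibration place the CH(OMe)2 group equatorial (4α), trans to the C5 substituent.

Step 8
Reactants: 11 tert-butyl{[(1R,2R,3S,4R)-4-(dimethoxymethyl)-3-ethenyl-2-methyl-2-(prop-2-en-1-yl)cyclohexyl]oxy}dimethylsilane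
Product: 12 (1S,2R,3R,6R)-3-[(tert-butyldimethylsilyl)oxy]-6-(dimethoxymethyl)-2-methyl-2-(2-oxoethyl)cyclohexane-1-carbaldehyde
Conditions: O3, CH2Cl2/MeOH, −78 °C; then Me2S
Reagents that add atoms: ozone, [O-][O+]=O
Why: Ozonolysis with reductive work-up cleaves both terminal alkenes to the 1,5-dialdehyde; the acetal and silyl ether are inert and no stereocentre is set (C5 stays epimerisable).

Step 9
Reactants: 12 (1S,2R,3R,6R)-3-[(tert-butyldimethylsilyl)oxy]-6-(dimethoxymethyl)-2-methyl-2-(2-oxoethyl)cyclohexane-1-carbaldehyde; 13 tert-butyl pyruvate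
Product: 15 tert-butyl 1β-[(tert-butyldimethylsilyl)oxy]-6α,15-epoxy-8α-hydroxy-15-methoxy-11-oxo-13-nor-eudesman-12-oate, via diol keto ester 14 (not isolated)
Conditions: MgBr2·OEt2 (1.2 equiv), i-Pr2NEt, 13 added slowly, CH2Cl2, −20 °C → rt; then PPTS (cat.), 4 Å MS, CH2Cl2, rt
Reagents that add atoms: none
Why: Proposed new method: a Mg(II)/amine soft-enolisation double aldol in which the methyl group of the Mg-chelated pyruvate adds first to the unhindered CH2CHO group and then, as a 6-enolexo aldol, to the ring formyl group, closing ring B with two C–C bonds; because both aldol steps and the enolisable C5 and C7 centres equilibrate, the all-equatorial trans-decalin (5αH, 6α-OH, 7β-acyl, 8α-OH) is expected as the thermodynamic product, and the subsequent PPTS transacetalisation, possible only for the 6α-OH/4α-acetal isomer, locks it as the 6,15-acetal; the closest known reactions are the Fischer–Baer/Lichtenthaler nitromethane–dialdehyde cyclisation and Mg- or Cu-mediated direct aldol additions of pyruvate esters.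

Step 10
Reactants: 15 tert-butyl 1β-[(tert-butyldimethylsilyl)oxy]-6α,15-epoxy-8α-hydroxy-15-methoxy-11-oxo-13-nor-eudesman-12-oate
Product: 16 tert-butyl 1β-[(tert-butyldimethylsilyl)oxy]-6α,15-epoxy-8α-hydroxy-15-methoxyeudesm-11(13)-en-12-oate
Conditions: Ph3PCH3Br, KHMDS (ylide 2.5 equiv), THF, −78 → 0 °C
Reagents that add atoms: methyltriphenylphosphonium bromide, C[P+](c1ccccc1)(c1ccccc1)c1ccccc1.[Br-]
Why: Wittig methylenation of the highly electrophilic ketone of the α-keto ester at low temperature gives the 1,1-disubstituted acrylate; C7 is already equatorial and is not changed.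

Step 11
Reactants: 16 tert-butyl 1β-[(tert-butyldimethylsilyl)oxy]-6α,15-epoxy-8α-hydroxy-15-methoxyeudesm-11(13)-en-12-oate; 17 acryloyl chloride
Product: 18 tert-butyl 8α-(acryloyloxy)-1β-[(tert-butyldimethylsilyl)oxy]-6α,15-epoxy-15-methoxyeudesm-11(13)-en-12-oate
Conditions: Et3N, DMAP (cat.), CH2Cl2, −20 → 0 °C
Reagents that add atoms: none
Why: DMAP-catalysed acylation (nucleophilic acyl substitution) of the only free hydroxyl group, 8α-OH (O6 is in the acetal, O1 is silylated); no stereocentre is changed.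

Step 12
Reactants: 18 tert-butyl 8α-(acryloyloxy)-1β-[(tert-butyldimethylsilyl)oxy]-6α,15-epoxy-15-methoxyeudesm-11(13)-en-12-oate; 19 formaldehyde
Product: 20 tert-butyl 1β-[(tert-butyldimethylsilyl)oxy]-6α,15-epoxy-8α-{[2-(hydroxymethyl)prop-2-enoyl]oxy}-15-methoxyeudesm-11(13)-en-12-oate
Conditions: DABCO (1 equiv), 37% aq. HCHO, 1,4-dioxane/H2O, rt
Reagents that add atoms: none
Why: Morita–Baylis–Hillman reaction: DABCO adds to the unsubstituted acrylate (the α-substituted tert-butyl acrylate has no α-H and cannot react) and the resulting enolate is hydroxymethylated by formaldehyde; no stereocentre is formed.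

Step 13
Reactants: 20 tert-butyl 1β-[(tert-butyldimethylsilyl)oxy]-6α,15-epoxy-8α-{[2-(hydroxymethyl)prop-2-enoyl]oxy}-15-methoxyeudesm-11(13)-en-12-oate
Product: 21 1β,6α-dihydroxy-8α-{[2-(hydroxymethyl)prop-2-enoyl]oxy}-15-oxoeudesm-11(13)-en-12-oic acid (target)
Conditions: TFA/H2O/CH2Cl2, 0 °C → rt; brief aq. NaHCO3 work-up, then acidify
Reagents that add atoms: water, O
Why: Acidolysis: aqueous TFA cleaves the tert-butyl ester (as isobutene), the silyl ether and the mixed cyclic acetal, releasing 6α-OH and the equatorial 4α-formyl group; no stereocentre is changed.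

**Compound list**

1 | 2-methylcyclopentane-1,3-dione | CC1C(=O)CCC1=O | starting material
2 | allyl bromide (3-bromoprop-1-ene) | C=CCBr | starting material
3 | 2-methyl-2-(prop-2-en-1-yl)cyclopentane-1,3-dione | C=CCC1(C)C(=O)CCC1=O | intermediate
4 | (2S,3S)-3-hydroxy-2-methyl-2-(prop-2-en-1-yl)cyclopentan-1-one (OH cis to allyl) | C=CC[C@]1(C)C(=O)CC[C@@H]1O | intermediate
5 | (1R,2S)-2-methyl-3-oxo-2-(prop-2-en-1-yl)cyclopentyl formate (O cis to CH3) | C=CC[C@]1(C)C(=O)CC[C@H]1OC=O | intermediate (not isolated)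
6 | (2S,3R)-3-hydroxy-2-methyl-2-(prop-2-en-1-yl)cyclopentan-1-one (OH cis to CH3) | C=CC[C@]1(C)C(=O)CC[C@H]1O | intermediate
7 | (2S,3R)-3-[(tert-butyldimethylsilyl)oxy]-2-methyl-2-(prop-2-en-1-yl)cyclopentan-1-one | C=CC[C@]1(C)C(=O)CC[C@H]1O[Si](C)(C)C(C)(C)C | intermediate
8 | tert-butyl{[(4S,5R)-2-ethenyl-4-methyl-4-(prop-2-en-1-yl)-1-oxaspiro[2.4]heptan-5-yl]oxy}dimethylsilane (diastereomers at C2/C3) | C=CC[C@]1(C)C2(OC2C=C)CC[C@H]1O[Si](C)(C)C(C)(C)C | intermediate
9 | (2R,3R,4R)-4-[(tert-butyldimethylsilyl)oxy]-2-ethenyl-3-methyl-3-(prop-2-en-1-yl)cyclohexan-1-one (major C2 epimer shown) | C=CC[C@]1(C)[C@@H](C=C)C(=O)CC[C@H]1O[Si](C)(C)C(C)(C)C | intermediate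
10 | tert-butyl{[(1R,2R,3S)-3-ethenyl-4-(methoxymethylidene)-2-methyl-2-(prop-2-en-1-yl)cyclohexyl]oxy}dimethylsilane (E/Z) | C=CC[C@]1(C)[C@@H](C=C)C(=COC)CC[C@H]1O[Si](C)(C)C(C)(C)C | intermediate (not isolated)
11 | tert-butyl{[(1R,2R,3S,4R)-4-(dimethoxymethyl)-3-ethenyl-2-methyl-2-(prop-2-en-1-yl)cyclohexyl]oxy}dimethylsilane | C=CC[C@]1(C)[C@@H](C=C)[C@H](C(OC)OC)CC[C@H]1O[Si](C)(C)C(C)(C)C | intermediate
12 | (1S,2R,3R,6R)-3-[(tert-butyldimethylsilyl)oxy]-6-(dimethoxymethyl)-2-methyl-2-(2-oxoethyl)cyclohexane-1-carbaldehyde (C1 epimerisable) | O=CC[C@]1(C)[C@@H](C=O)[C@H](C(OC)OC)CC[C@H]1O[Si](C)(C)C(C)(C)C | intermediate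
13 | tert-butyl pyruvate (pyruvic acid carried as its tert-butyl ester) | CC(=O)C(=O)OC(C)(C)C | starting material
14 | tert-butyl 1β-[(tert-butyldimethylsilyl)oxy]-6α,8α-dihydroxy-15,15-dimethoxy-11-oxo-13-nor-eudesman-12-oate (4βH,5αH,7αH,10β-CH3) | O[C@H]1C[C@]2(C)[C@@H]([C@@H](O)[C@@H]1C(=O)C(=O)OC(C)(C)C)[C@H](C(OC)OC)CC[C@H]2O[Si](C)(C)C(C)(C)C | intermediate (not isolated)
15 | tert-butyl 1β-[(tert-butyldimethylsilyl)oxy]-6α,15-epoxy-8α-hydroxy-15-methoxy-11-oxo-13-nor-eudesman-12-oate (both C15 anomers) | O[C@H]1C[C@]2(C)[C@@H]([C@@H](O3)[C@@H]1C(=O)C(=O)OC(C)(C)C)[C@H](C3OC)CC[C@H]2O[Si](C)(C)C(C)(C)C | intermediate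
16 | tert-butyl 1β-[(tert-butyldimethylsilyl)oxy]-6α,15-epoxy-8α-hydroxy-15-methoxyeudesm-11(13)-en-12-oate | O[C@H]1C[C@]2(C)[C@@H]([C@@H](O3)[C@@H]1C(=C)C(=O)OC(C)(C)C)[C@H](C3OC)CC[C@H]2O[Si](C)(C)C(C)(C)C | intermediate
17 | acryloyl chloride (prop-2-enoyl chloride) | C=CC(Cl)=O | starting material
18 | tert-butyl 8α-(acryloyloxy)-1β-[(tert-butyldimethylsilyl)oxy]-6α,15-epoxy-15-methoxyeudesm-11(13)-en-12-oate | C=CC(=O)O[C@H]1C[C@]2(C)[C@@H]([C@@H](O3)[C@@H]1C(=C)C(=O)OC(C)(C)C)[C@H](C3OC)CC[C@H]2O[Si](C)(C)C(C)(C)C | intermediate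
19 | formaldehyde | C=O | starting material
20 | tert-butyl 1β-[(tert-butyldimethylsilyl)oxy]-6α,15-epoxy-8α-{[2-(hydroxymethyl)prop-2-enoyl]oxy}-15-methoxyeudesm-11(13)-en-12-oate | C=C(CO)C(=O)O[C@H]1C[C@]2(C)[C@@H]([C@@H](O3)[C@@H]1C(=C)C(=O)OC(C)(C)C)[C@H](C3OC)CC[C@H]2O[Si](C)(C)C(C)(C)C | intermediate
21 | 1β,6α-dihydroxy-8α-{[2-(hydroxymethyl)prop-2-enoyl]oxy}-15-oxoeudesm-11(13)-en-12-oic acid, (1R,4R,5S,6R,7S,8S,10R) | C=C(CO)C(=O)O[C@H]1C[C@]2(C)[C@@H]([C@@H](O)[C@@H]1C(=C)C(=O)O)[C@H](C=O)CC[C@H]2O | target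

**Step count and risks**

Total step count: 13. Longest linear sequence: 13 (the route is fully linear).

Steps most likely to fail:

Step 9 (the new [5+1] double aldol). Risks are self-aldol of the pyruvate, dehydration of the β-hydroxy α-keto ester, and incomplete equilibration to the all-equatorial isomer. The fallback uses known chemistry, sets out from 12 and comes back at 14. Wittig olefination of the unhindered CH2CHO group of 12 with tert-butyl 2-oxo-3-(triphenylphosphoranylidene)propanoate (CH2Cl2, rt; the α-branched ring aldehyde is left) gives the (E)-enone keto ester F1. A copper-catalysed conjugate borylation with intramolecular aldol trapping (B2pin2, CuCl, dppf, NaOt-Bu, THF; borylative aldol cyclisation) then closes ring B to the C8 pinacolboronate F2, whose C7 centre can equilibrate to equatorial. Oxidation with NaBO3 (THF/H2O, retention at C8) gives diol 14, which is treated with PPTS as in step 9 to reach 15.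

Step 6 (semipinacol ring expansion, together with the oxirane formation of step 5). Risks are migration of the CH2 carbon instead of C10, capture of the allyl cation, and isomerisation of the β,γ-unsaturated ketone. The fallback sets out from 7 and comes back at 9, using the Taguchi–Nozaki β-oxido carbenoid ring expansion. LiCHBr2 (from CH2Br2 and LiTMP, THF, −78 °C) adds to 7 to give the dibromomethyl carbinol F3. n-BuLi then effects bromine–lithium exchange and the 1,2-shift of the more substituted carbon, giving the regiodefined ring-expanded lithium enolate F4. Palladium-catalysed α-vinylation of this enolate with vinyl bromide (Pd(dba)2, Q-Phos, THF) gives 9.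

Step 12 (late-stage Morita–Baylis–Hillman reaction). Risks are slow reaction of the hindered acrylate and ether dimers from oxa-Michael addition. The fallback sets out from 16 and comes back at 21, attaching the complete side chain by esterification. Methyl 2-(hydroxymethyl)acrylate is silylated (TBSCl, imidazole) to F5 and saponified (LiOH, THF/H2O) to the acid F6. Esterification of 16 with F6 (EDC, DMAP, CH2Cl2) gives the silyl-protected ester F7, and the acid treatment of step 13 (TFA/H2O/CH2Cl2) converts F7 into 21.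

**Further compounds**

F1 | step 9 | tert-butyl (E)-2-oxopent-3-enoate carrying at C5 the ring of 12 (CH2CHO arm of 12 turned into CH2–CH=CH–CO–CO2t-Bu, ring CHO kept) | CC(C)(C)OC(=O)C(=O)/C=C/C[C@]1(C)[C@@H](C=O)[C@H](C(OC)OC)CC[C@H]1O[Si](C)(C)C(C)(C)C
F2 | step 9 | tert-butyl 1β-[(tert-butyldimethylsilyl)oxy]-6α-hydroxy-15,15-dimethoxy-11-oxo-8α-(4,4,5,5-tetramethyl-1,3,2-dioxaborolan-2-yl)-13-nor-eudesman-12-oate | CC1(C)OB(OC1(C)C)[C@H]2C[C@]3(C)[C@@H]([C@@H](O)[C@@H]2C(=O)C(=O)OC(C)(C)C)[C@H](C(OC)OC)CC[C@H]3O[Si](C)(C)C(C)(C)C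
F3 | step 6 | (2S,3R)-3-[(tert-butyldimethylsilyl)oxy]-1-(dibromomethyl)-2-methyl-2-(prop-2-en-1-yl)cyclopentan-1-ol (both C1 epimers) | C=CC[C@]1(C)C(O)(C(Br)Br)CC[C@H]1O[Si](C)(C)C(C)(C)C
F4 | step 6 | lithium (3R,4R)-4-[(tert-butyldimethylsilyl)oxy]-3-methyl-3-(prop-2-en-1-yl)cyclohex-1-en-1-olate | C=CC[C@]1(C)C=C([O-])CC[C@H]1O[Si](C)(C)C(C)(C)C.[Li+]
F5 | step 12 | methyl 2-{[(tert-butyldimethylsilyl)oxy]methyl}prop-2-enoate | C=C(CO[Si](C)(C)C(C)(C)C)C(=O)OC
F6 | step 12 | 2-{[(tert-butyldimethylsilyl)oxy]methyl}prop-2-enoic acid | C=C(CO[Si](C)(C)C(C)(C)C)C(=O)O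
F7 | step 12 | tert-butyl 1β-[(tert-butyldimethylsilyl)oxy]-8α-[(2-{[(tert-butyldimethylsilyl)oxy]methyl}prop-2-enoyl)oxy]-6α,15-epoxy-15-methoxyeudesm-11(13)-en-12-oate | C=C(CO[Si](C)(C)C(C)(C)C)C(=O)O[C@H]1C[C@]2(C)[C@@H]([C@@H](O3)[C@@H]1C(=C)C(=O)OC(C)(C)C)[C@H](C3OC)CC[C@H]2O[Si](C)(C)C(C)(C)C
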